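The target is a meso 2,3-dibenzylsuccinyl chain (C1–C4) whose two carbonyl carbons, C1 and C4, each carry the same 2,4-dihydroxyphenyl ring A, while C2 and C3 carry the 4-hydroxybenzyl arms (ring B). Both C1–ring A and C4–ring A bonds are therefore cut at once. A single two-directional Liebeskind–Srogl coupling of a meso bis(S-ethyl thioester) with a ring A boronic acid forms both aryl ketones under neutral conditions, so the epimerisable C2/C3 centres and the furan-prone 1,4-diketone are untouched. The precursor, with all phenols as benzyl ethers, gets its meso configuration earlier from syn bis(methoxycarbonylation) of a Z-alkene.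

Key step: step 6

Remark: C2 and C3 of the target are (2S,3R) with identical substituent sets, so the compound is the achiral meso diastereomer and only relative configuration has to be controlled. The ring A boronic acid and ethynylmagnesium bromide (0.5 M in THF) are taken as catalogue compounds.

Step 1
Reactants: 1 4-(benzyloxy)benzyl chloride; 2 ethynylmagnesium bromide
Product: 3 1-(benzyloxy)-4-(prop-2-yn-1-yl)benzene
Conditions: 1 (1.0 equiv), 2 (0.5 M in THF, 1.5 equiv), CuCl (5 mol %), THF, 0 → 50 °C; aq NH4Cl
Reagents that add atoms: none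
Why: Copper-catalysed sp–sp3 substitution of the activated benzylic chloride by the alkynyl Grignard reagent (alkynyl Grignard alkylation) is the standard entry to 3-arylprop-1-ynes, the excess of 2 holds back a second benzylation, and no stereocentre is formed.

Step 2
Reactants: 3 1-(benzyloxy)-4-(prop-2-yn-1-yl)benzene; 1 4-(benzyloxy)benzyl chloride
Product: 5 1,4-bis(4-(benzyloxy)phenyl)but-2-yne, via alkynylmagnesium bromide 4 (not isolated)
Conditions: 3 (1.0 equiv), EtMgBr (1.05 equiv), THF, 0 → 40 °C; then CuCl (5 mol %), 1 (1.0 equiv), 50 °C; aq NH4Cl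
Reagents that add atoms: none
Why: EtMgBr removes the terminal alkyne hydrogen to give the alkynyl Grignard 4, and the same copper-catalysed alkynyl Grignard alkylation with one further molecule of 1 closes the symmetric 1,4-diarylbut-2-yne; no stereocentre is formed.

Step 3
Reactants: 5 1,4-bis(4-(benzyloxy)phenyl)but-2-yne
Product: 6 (Z)-1,4-bis(4-(benzyloxy)phenyl)but-2-ene
Conditions: H2 (1 atm), Pd/CaCO3 poisoned with Pb(OAc)2, quinoline, EtOAc, 20 °C, stopped after one equivalent of H2
Reagents that add atoms: none
Why: Lindlar semihydrogenation delivers both hydrogens to one face of the alkyne on the lead-poisoned palladium surface, which should give the Z-alkene without hydrogenolysis of the aryl benzyl ethers; this Z geometry fixes the later meso relationship.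

Step 4
Reactants: 6 (Z)-1,4-bis(4-(benzyloxy)phenyl)but-2-ene
Product: 7 dimethyl meso-(2R,3S)-2,3-bis(4-(benzyloxy)benzyl)succinate
Conditions: CO (3 atm), MeOH–THF, PdCl2 (5 mol %), CuCl2 (2.2 equiv), NaOAc (2.2 equiv), 25 °C
Reagents that add atoms: carbon monoxide [C-]#[O+]; methanol CO
Why: In this palladium-catalysed oxidative bis(alkoxycarbonylation), a methoxycarbonyl–palladium species (divalent palladium) adds syn across the Z-alkene, CO inserts into the new Pd–C bond with retention and methanolysis releases the diester, so both CO2Me groups land on the same face and C2/C3 are set as the meso pair by the alkene geometry; CuCl2 (divalent copper) reoxidises zerovalent palladium and NaOAc buffers the HCl.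

Step 5
Reactants: 7 dimethyl meso-(2R,3S)-2,3-bis(4-(benzyloxy)benzyl)succinate; 8 ethanethiol
Product: 10 S,S-diethyl meso-2,3-bis(4-(benzyloxy)benzyl)butanebis(thioate), via dimethylaluminium ethanethiolate 9 (not isolated)
Conditions: Me3Al (4.4 equiv), 8 (4.4 equiv), CH2Cl2, 0 °C; then 7, 0 → 25 °C; cold 1 M aq HCl quench
Reagents that add atoms: none
Why: In this aluminium thiolate transesterification, Me3Al and 8 give Me2AlSEt (9), whose Lewis-acidic aluminium activates each ester carbonyl while the thiolate is transferred; the exchange is non-basic and, run cold with only a small excess, should leave the α-stereocentres and benzyl ethers intact.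

Step 6
Reactants: 10 S,S-diethyl meso-2,3-bis(4-(benzyloxy)benzyl)butanebis(thioate); 11 (2,4-bis(benzyloxy)phenyl)boronic acid
Product: 12 meso-2,3-bis(4-(benzyloxy)benzyl)-1,4-bis(2,4-bis(benzyloxy)phenyl)butane-1,4-dione
Conditions: 11 (3.0 equiv), Pd2(dba)3 (5 mol %), P(2-furyl)3 (30 mol %), Cu(O2CC4H3S) (copper thiophene-2-carboxylate, monovalent copper; 3.3 equiv), THF, 50 °C, argon
Reagents that add atoms: none
Why: This is a Liebeskind–Srogl thioester–boronic acid ketone synthesis applied at both ends of the chain: zerovalent palladium inserts into each C(acyl)–S bond, Cu(O2CC4H3S) (monovalent copper) binds the ethanethiolate while its carboxylate activates boron so that the 2,4-bis(benzyloxy)phenyl group passes to palladium, and reductive elimination forms C1–ring A and then C4–ring A. The closest known reaction type is the coupling of S-alkyl thioesters, α-branched and α-stereogenic ones included, with arylboronic acids. No ring closes and no stereocentre is created; the meso C2/C3 pair set in step 4 is only carried through. The step needs retention at C2 and C3 and exactly one aryl group per acyl carbon: with no added base or acid the α-hydrogens and the emerging 1,4-diketone are left alone (no enolisation, no furan formation), and the aryl ketone cannot react again because only a C–S bond undergoes oxidative addition. An excess of 11 and of the copper salt should offset protodeboronation of the electron-rich, ortho-substituted boronic acid and push the more hindered second coupling to completion.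

Step 7
Reactants: 12 meso-2,3-bis(4-(benzyloxy)benzyl)-1,4-bis(2,4-bis(benzyloxy)phenyl)butane-1,4-dione
Product: 13 meso-(2R,3S)-1,4-bis(2,4-dihydroxyphenyl)-2,3-bis(4-hydroxybenzyl)butane-1,4-dione (target)
Conditions: H2 (1 atm), Pd/C (10 %), EtOAc–THF, 20 °C, stopped at complete debenzylation
Reagents that add atoms: none
Why: Catalytic hydrogenolysis cleaves the six aryl benzyl ethers to toluene and free phenols under neutral, aprotic conditions; the aryl ketones, deactivated by the electron-rich rings and by the 2-hydroxy hydrogen bond once unveiled, should not be reduced, and without acid or base the meso centres and the 1,4-diketone persist.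

Compound list
1 | 4-(benzyloxy)benzyl chloride | ClCc1ccc(OCc2ccccc2)cc1 | starting material
2 | ethynylmagnesium bromide | C#C[Mg]Br | starting material
3 | 1-(benzyloxy)-4-(prop-2-yn-1-yl)benzene | C#CCc1ccc(OCc2ccccc2)cc1 | intermediate
4 | (3-(4-(benzyloxy)phenyl)prop-1-yn-1-yl)magnesium bromide | Br[Mg]C#CCc1ccc(OCc2ccccc2)cc1 | intermediate
5 | 1,4-bis(4-(benzyloxy)phenyl)but-2-yne | O(Cc1ccccc1)c1ccc(CC#CCc2ccc(OCc3ccccc3)cc2)cc1 | intermediate
6 | (Z)-1,4-bis(4-(benzyloxy)phenyl)but-2-ene | O(Cc1ccccc1)c1ccc(C/C=C\Cc2ccc(OCc3ccccc3)cc2)cc1 | intermediate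
7 | dimethyl meso-(2R,3S)-2,3-bis(4-(benzyloxy)benzyl)succinate | COC(=O)[C@@H](Cc1ccc(OCc2ccccc2)cc1)[C@@H](Cc1ccc(OCc2ccccc2)cc1)C(=O)OC | intermediate
8 | ethanethiol | CCS | starting material
9 | dimethylaluminium ethanethiolate | CCS[Al](C)C | intermediate
10 | S,S-diethyl meso-2,3-bis(4-(benzyloxy)benzyl)butanebis(thioate) | CCSC(=O)[C@@H](Cc1ccc(OCc2ccccc2)cc1)[C@@H](Cc1ccc(OCc2ccccc2)cc1)C(=O)SCC | intermediate
11 | (2,4-bis(benzyloxy)phenyl)boronic acid | OB(O)c1ccc(OCc2ccccc2)cc1OCc1ccccc1 | starting material
12 | meso-2,3-bis(4-(benzyloxy)benzyl)-1,4-bis(2,4-bis(benzyloxy)phenyl)butane-1,4-dione | O=C(c1ccc(OCc2ccccc2)cc1OCc1ccccc1)[C@@H](Cc1ccc(OCc2ccccc2)cc1)[C@@H](Cc1ccc(OCc2ccccc2)cc1)C(=O)c1ccc(OCc2ccccc2)cc1OCc1ccccc1 | intermediate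
13 | meso-(2R,3S)-1,4-bis(2,4-dihydroxyphenyl)-2,3-bis(4-hydroxybenzyl)butane-1,4-dione | O=C(c1ccc(O)cc1O)[C@@H](Cc1ccc(O)cc1)[C@@H](Cc1ccc(O)cc1)C(=O)c1ccc(O)cc1O | target

Total step count: 7
Longest linear sequence: 7 steps (1 → 3 → 5 → 6 → 7 → 10 → 12 → 13)

Steps most likely to fail

Step 6. Oxidative addition and transmetalation may be slow at two hindered, α-branched acyl centres with an ortho-substituted boronic acid. Protodeboronation and homocoupling of 11 could then outrun the second acyl–aryl coupling and stop the sequence after one ketone has formed. The fallback is a two-directional Weinreb ketone synthesis that sets out from diester 7. Me3Al and MeNH(OMe)·HCl in CH2Cl2 at 0 → 25 °C should convert 7 into meso-N1,N4-dimethoxy-N1,N4-dimethyl-2,3-bis(4-(benzyloxy)benzyl)succinamide F1. (2,4-Bis(benzyloxy)phenyl)magnesium bromide F2, made from commercial 1-bromo-2,4-bis(benzyloxy)benzene and Mg turnings in THF, is then added at −20 → 0 °C. The chelated tetrahedral adducts hold both carbonyls until a cold aq NH4Cl quench, which limits enolisation and over-addition. This returns to the route at 12.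

Step 4. Palladium hydride species may isomerise the alkene (Z to E, or migration into conjugation with ring B), and β-hydride elimination may follow the first insertion. Either would erode the syn relationship or give unsaturated mono-esters. The fallback is a stereospecific double carbonylation of the epoxide, setting out from 6. mCPBA with NaHCO3 in CH2Cl2 should give cis-2,3-bis(4-(benzyloxy)benzyl)oxirane F3. With [(ClTPP)Al(THF)2][Co(CO)4] (ClTPP = meso-tetrakis(4-chlorophenyl)porphyrinato), CO (60 bar), 1,4-dioxane, 90 °C, F3 should pass through trans-3,4-bis(4-(benzyloxy)benzyl)oxetan-2-one F4 to cis-3,4-bis(4-(benzyloxy)benzyl)dihydrofuran-2,5-dione F5. Each carbonylation inverts one of the two carbons, so the cis-epoxide maps onto the cis (meso) anhydride. Warm MeOH opens F5 to racemic 4-methoxy-4-oxo-2,3-bis(4-(benzyloxy)benzyl)butanoic acid F6, and Me3SiCHN2 in MeOH–toluene methylates it. This returns to the route at 7.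

Step 1. The electron-rich benzylic chloride may homocouple, the first-formed terminal alkyne may be benzylated a second time in the flask, and the skipped alkyne may isomerise to an allene under the basic Grignard conditions. The fallback is a two-fold Stille coupling under neutral conditions, setting out from 1: Bu3SnC≡CSnBu3 (0.5 equiv), Pd(PPh3)4, toluene, 80 °C. Alkynyl transfer from tin to the benzylpalladium chloride at both ends should give the symmetric alkyne directly, bypassing 3 and returning to the route at 5.

Further compounds
F1 | step 6 | meso-N1,N4-dimethoxy-N1,N4-dimethyl-2,3-bis(4-(benzyloxy)benzyl)succinamide | CON(C)C(=O)[C@@H](Cc1ccc(OCc2ccccc2)cc1)[C@@H](Cc1ccc(OCc2ccccc2)cc1)C(=O)N(C)OC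
F2 | step 6 | (2,4-bis(benzyloxy)phenyl)magnesium bromide | Br[Mg]c1ccc(OCc2ccccc2)cc1OCc1ccccc1
F3 | step 4 | cis-2,3-bis(4-(benzyloxy)benzyl)oxirane (meso) | O(Cc1ccccc1)c1ccc(C[C@H]2O[C@H]2Cc2ccc(OCc3ccccc3)cc2)cc1
F4 | step 4 | trans-3,4-bis(4-(benzyloxy)benzyl)oxetan-2-one (racemic, one enantiomer drawn) | O=C1O[C@H](Cc2ccc(OCc3ccccc3)cc2)[C@H]1Cc1ccc(OCc2ccccc2)cc1
F5 | step 4 | cis-3,4-bis(4-(benzyloxy)benzyl)dihydrofuran-2,5-dione (meso) | O=C1OC(=O)[C@H](Cc2ccc(OCc3ccccc3)cc2)[C@@H]1Cc1ccc(OCc2ccccc2)cc1
F6 | step 4 | 4-methoxy-4-oxo-2,3-bis(4-(benzyloxy)benzyl)butanoic acid (racemic, relative configuration as in 7, one enantiomer drawn) | COC(=O)[C@@H](Cc1ccc(OCc2ccccc2)cc1)[C@@H](Cc1ccc(OCc2ccccc2)cc1)C(=O)O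
F0 | step 1 | none | none
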